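Every bit of substrate charged is either still substrate or has reacted, so I reckon only the small reacted part and take it from the whole.

| flask | substrate | reagent in the second phase | remark | time | volume of the second phase over the first |
|---|---|---|---|---|---|
| Monday's | 13 mM | 24 mM | run made earlier |  |  |
| Thursday's | 30 mM | 24 mM | run made earlier |  |  |
| Sunday's | 20 mM | 48 mM | run made earlier |  |  |
| flask | 20 mM | 24.0 mM |  | 8.0 min | 1.0 |

| run | time / min | target / % | substrate / % |
|---|---|---|---|
| Monday's | 0.500 | 0 | 101 |
| Monday's | 1.33 | 0 | 100 |
| Monday's | 2.50 | 3 | 98 |
| Monday's | 4.00 | 4 | 92 |
| Monday's | 6.00 | 2 | 91 |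
| Monday's | 8.00 | 5 | 88 |
| Monday's | 10.0 | 6 | 83 |
| Thursday's | 0.500 | 0 | 102 |
| Thursday's | 1.33 | 3 | 102 |
| Thursday's | 2.50 | 1 | 95 |
| Thursday's | 4.00 | 1 | 96 |
| Thursday's | 6.00 | 1 | 93 |
| Thursday's | 8.00 | 0 | 92 |
| Thursday's | 10.0 | 0 | 90 |
| Sunday's | 0.833 | 2 | 101 |
| Sunday's | 1.33 | 3 | 99 |
| Sunday's | 2.50 | 5 | 96 |
| Sunday's | 5.00 | 7 | 87 |
| Sunday's | 10.0 | 8 | 70 |

(standard deviation of a reading: 1.5 percentage points)

- how much target and product in the second phase together there is at 8.0 min, in percent of the substrate charged
- part of the substrate charged that has reacted at 8.0 min

- what is said of target includes product in the second phase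
- in the second phase: reagent in the second phase, product in the second phase; everything else is in the first
- charges count per volume of the first phase; a concentration in a rate is the amount of a species over the volume of its own phase; every rate counts per litre of the first phase
- the earlier runs hold the two phases in the same ratio of volumes as the flask asked about

By their last readings, at 10.0 min, Monday's run has lost substrate at a mean 0.221 mM min⁻¹ and Thursday's at 0.300 mM min⁻¹, both with the flask's reagent charge. A straight line between them gives 0.254 mM min⁻¹ at the flask's [substrate] of 20 mM. I fold rate, time and charge into one number for the flask, 10.1%: the turnover fraction, loss rate times time over charge. It is my estimate of the part reacted at 8.0 min, and each reading behind it carries a scatter of 1.5 percentage points.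

One number does not give the target, because the loss splits: Monday's run ends with 6% target and Thursday's with 0%. Sunday's run has the flask's substrate charge but twice its reagent, and shows 0.267 of its loss as target, a reading of the selectivity. Taking that share, I expect 2.70% target in the flask.

The forecast says 2.7% and 10%, noting that “Target selectivity falls sharply with substrate”. The flask gives 3.07% and 11.7%.

    reagent in the reaction phase ⇌ reagent in the second phase, rate k1*([reagent in the reaction phase] - [reagent in the second phase]/K1) per volume of the first phase (partition coefficient = 2.00, kL = 4.68 × 10⁻⁴ s⁻¹)
    substrate + reagent in the reaction phase ⇌ target (K = 37.6 L mol⁻¹, k = 6.17 L mol⁻¹ s⁻¹)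
    target ⇌ product in the second phase, rate k3*([target] - [product in the second phase]/K3) per volume of the first phase (partition coefficient = 2.33, kL = 0.00103 s⁻¹)
    target → decomposed product (k = 0.00131 s⁻¹)
    target → over-reaction product (k = 0.00164 s⁻¹)
    substrate + target → side product (k = 0.230 L mol⁻¹ s⁻¹)

The flask's reacted part stands 1.6 points above the turnover fraction, while at 3.0 min the same flask has 3.35% reacted against the 3.81% that the number reads, so its mean loss rate grows from 0.223 mM min⁻¹ to 0.292 mM min⁻¹. With the concentrations as charged, reaction-phase target has a half-life of 2.5 min by joining substrate into side product alone, shorter than the 8.8 min by passing into decomposed product alone. At 8.00 min the flask holds 6.43% side product, which counts as two in every percentage, against 0.980% decomposed product.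

The earlier runs and the new flask were computed with made-up constants; noise was put on by code.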